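Partner stands to starting material at a ratio of 5.00 equiv, so starting material is the limiting reagent, and the books are kept in percent of its charge.

| setting | south-east | north-east | flask |
|---|---|---|---|
| starting material | 0.20 M | 0.20 M | 0.20 M |
| partner | 3.4 equiv | 7.5 equiv | 5.00 equiv |
| remark | run made earlier | run made earlier |  |
| time |  |  | 8.0 h |

| run | time / h | target / % | starting material / % |
|---|---|---|---|
| south-east | 0.100 | 65 | 32 |
| south-east | 0.200 | 83 | 16 |
| south-east | 0.417 | 88 | 8 |
| south-east | 1.00 | 86 | 8 |
| south-east | 2.00 | 84 | 7 |
| south-east | 4.00 | 75 | 3 |
| south-east | 10.0 | 60 | 4 |
| north-east | 0.100 | 86 | 8 |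
| north-east | 0.200 | 94 | 2 |
| north-east | 0.417 | 91 | 2 |
| north-east | 1.00 | 89 | 3 |
| north-east | 2.00 | 88 | 2 |
| north-east | 4.00 | 81 | 1 |
| north-east | 10.0 | 62 | 3 |

(each reading ± 1.5 percentage points)

- what was read earlier has a scatter of 1.5 percentage points, one standard deviation
- a reading or a percentage of target counts all its forms, free or not
- a reading of starting material is of its free form alone

- the best time, 8.0 h at the latest, for target
- the amount of target, in percent of the starting material charged, at that time
- earliest time at which at least nineteen twentieths of that best amount are there
- latest time at which they still are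

The ledger has three entries, read at 0.417 h and 10.0 h. Free starting material goes from 8% to 4% in the south-east run and from 2% to 3% in the north-east run. Target goes from 88% to 60% and from 91% to 62%. The remainder, charged moles found in neither entry, grows from 4.00% to 36.0% and from 7.00% to 35.0%.

So the remainder grows as target falls: target loses 28 percentage points in the south-east run and 29 points in the north-east run, although the partner charges differ. Their mean over the interval, 0.0297 h⁻¹, is the drain, the fraction of the charge leaving target each hour. It is a reading and carries the scatter.

The forecast gives 92% at 0.35 h, with the window opening at 0.17 h and shutting at 2 h, the latter since “both runs sit near 95% of their peak at 2 h”. My own count differs slightly: the margin of 4.6 points lasts 1.55 h at the drain, which shuts the window near 1.90 h.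

The flask peaks at 90.6% at 0.363 h, crystals counted in target, and its window runs from 0.158 h to 2.00 h, so the forecast stands.

    crystals ⇌ target, rate k1*(cs1 - [target]) while solid is left; crystals form when [target] > cs1 (solubility = 21.0 mM, k = 1.12 min⁻¹)
    starting material + partner ⇌ isomer of the product (K = 156 L mol⁻¹, k = 0.0166 L mol⁻¹ min⁻¹)
    starting material + partner ⇌ target (K = 3.40 L mol⁻¹, k = 0.363 L mol⁻¹ min⁻¹)

In the flask the remainder is the isomer of the product, 5.59% at 0.363 h and 27.2% at 8.00 h. The neighbour flask with 1.20 equiv of partner reaches a best of 62.9%, less than the forecast's 92%. From the flask's peak, the drain predicts 67.9% at 8.00 h, where the flask holds 69.1%. Carried on to 20 h, it predicts 32.2%, where the flask left that long holds 37.1%.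

Readings and results were generated by integration for substances that don't exist, noise included.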